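**Plan** (eudesmane numbering: ring A = C1–C5/C10, ring B = C5–C10, C14 on C10, C15 on C4, C11–C13 on C7)

1. Cuts: the C12 methyl ester and the C11=C13 methylene (back to a C7 allyl group), the C8 acetate and C3 enoate C–O bonds, C7–C11 (allylation next to a C8 ketone), then C1–C2 and C2–C3 (C2 excised, C1–C3 rejoined), then C5–C10, C1–C3 and C3–C4 (enyne cyclocarbonylation) and C8–C9 (aldehyde methallylation).
2. Enabling feature: ring A in its ketone form is a 2-methylcyclohex-2-enone (C3=O, C4–CH3, C4=C5, quaternary C10). Its five-membered homologue lacking C2 is a 2-methylcyclopent-2-enone fused to ring B, which is the Pauson–Khand product of a 1,7-enyne and has C1 as its only enolisable α-carbon, so C2 can be inserted between C1 and C3.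
3. Forward order: hex-4-ynal and a methallyl unit give the acyclic enyne; one Pauson–Khand reaction closes ring B and the 2-nor ring A together; ring A is enlarged from five to six members; ring A is reduced and esterified; ring B is then taken through C8 ketone, C7 allyl, 8β-acetate and acrylate.
4. Stereochemistry: the C8 carbinol comes from a catalyst-controlled Keck methallylation and relays to C10 in the Pauson–Khand step (silyloxy equatorial, C14 axial), after which it is erased by oxidation. C3 comes from a Luche reduction anti to C14, C7 from equilibration next to the C8 ketone (equatorial), C8 from equatorial hydride delivery (axial 8β-OH), and the E-enoate from the purchased acid.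

Key step: step 6

Assumption: tributyl(2-methylprop-2-en-1-yl)stannane (3) and (2E)-3-methylpent-2-enoic acid (13) are purchased, 13 as the pure E isomer, whose geometry is carried unchanged into the C3 ester.

**Step 1**
Reactants: 1 hex-4-yn-1-ol
Product: 2 hex-4-ynal
Conditions: Dess–Martin periodinane, CH2Cl2, 0 °C to rt; used as a concentrated solution
Reagents that add atoms: none
Why: Dess–Martin oxidation of a primary alcohol stops at the aldehyde and leaves the internal alkyne untouched.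

**Step 2**
Reactants: 2 hex-4-ynal; 3 tributyl(2-methylprop-2-en-1-yl)stannane
Product: 4 (4R)-2-methylnon-1-en-7-yn-4-ol
Conditions: (S)-BINOL (10 mol%), Ti(OiPr)4 (10 mol%), 4 Å MS, CH2Cl2, −20 °C; aq NaHCO3
Reagents that add atoms: none
Why: Keck catalytic asymmetric methallylation, in which the (S)-BINOL–Ti(OiPr)4 Lewis acid should direct the stannane to the aldehyde face that gives the (4R)-carbinol (future C8), as for other unbranched aliphatic aldehydes.

**Step 3**
Reactants: 4 (4R)-2-methylnon-1-en-7-yn-4-ol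
Product: 5 (4R)-4-[(tert-butyldimethylsilyl)oxy]-2-methylnon-1-en-7-yne
Conditions: TBSCl, imidazole, DMF, rt
Reagents that add atoms: tert-butyldimethylsilyl chloride CC(C)(C)[Si](C)(C)Cl
Why: Standard silylation of a secondary alcohol; the silyl ether tolerates the cobalt, amide-base, zinc and iron reagents that follow.

**Step 4**
Reactants: 5 (4R)-4-[(tert-butyldimethylsilyl)oxy]-2-methylnon-1-en-7-yne
Product: 6 (6R,7aS)-6-[(tert-butyldimethylsilyl)oxy]-3,7a-dimethyl-1,4,5,6,7,7a-hexahydro-2H-inden-2-one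
Conditions: Co2(CO)8 (20 mol%), tetramethylthiourea (cat.), CO (1 atm), toluene, 70 °C
Reagents that add atoms: carbon monoxide [C-]#[O+]
Why: Intramolecular Pauson–Khand reaction closes ring B (C5–C10) and the cyclopentenone (C1–C3, C3–C4) at once, and the chair-like ring-B transition state with the C8 silyloxy group equatorial and C14 axial should set C10 with C14 trans to the silyloxy group, the minor C10 epimer being removed by chromatography.

**Step 5**
Reactants: 6 (6R,7aS)-6-[(tert-butyldimethylsilyl)oxy]-3,7a-dimethyl-1,4,5,6,7,7a-hexahydro-2H-inden-2-one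
Product: 7 (6R,7aS)-6-[(tert-butyldimethylsilyl)oxy]-3,7a-dimethyl-2-[(trimethylsilyl)oxy]-5,6,7,7a-tetrahydro-4H-indene
Conditions: LiN(i-Pr)2 (LDA), THF, −78 °C; TMSCl, Et3N, −78 to 0 °C; non-aqueous work-up, used at once
Reagents that add atoms: chlorotrimethylsilane C[Si](C)(C)Cl
Why: Kinetic α′-deprotonation of the enone at C1 (the only α-CH2; γ-deprotonation at C6 is slower at −78 °C) and O-silylation give the cross-conjugated silyl dienol ether, which cannot undergo hydrogen shifts because C10 is quaternary.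

**Step 6**
Reactants: 7 (6R,7aS)-6-[(tert-butyldimethylsilyl)oxy]-3,7a-dimethyl-2-[(trimethylsilyl)oxy]-5,6,7,7a-tetrahydro-4H-indene
Product: 10 (4aS,6R)-6-[(tert-butyldimethylsilyl)oxy]-1,4a-dimethyl-5,6,7,8-tetrahydronaphthalen-2(4aH)-one, via siloxycyclopropane 8 (not isolated), via beta-chloro ketone 9 (not isolated)
Conditions: Et2Zn, CH2I2, CH2Cl2, 0 °C to rt; aq NH4Cl/pyridine work-up, crude; FeCl3, pyridine, DMF, 0 °C to rt; crude; NaOAc, MeOH, reflux
Reagents that add atoms: diiodomethane ICI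
Why: The zinc carbenoid (Simmons–Smith reagent from Et2Zn/CH2I2) transfers CH2 in a concerted [2+1] step to the C1=C3 silyl enol ether bond to give 8; FeCl3 then replaces silicon at oxygen by trivalent iron, one-electron oxidation gives a cyclopropyloxy radical whose β-scission breaks the internal C1–C3 bond, the ring-enlarged C1 radical takes chlorine from a second FeCl3 to give 9, and NaOAc removes HCl (E1cB) to the C1=C2 enone 10. The closest known reaction is the FeCl3-mediated one-carbon homologation of cycloalkanone silyl enol ethers to cycloalk-2-enones through siloxycyclopropanes, which has also been applied to cross-conjugated siloxy dienes derived from cycloalkenones. The only ring closed is the transient cyclopropane (concerted syn methylene transfer); six-membered ring A is not formed by cyclisation but by scission of the zero-atom bridge of the bicyclo[3.1.0]hexene, so that C1–C2 and C2–C3 are new and C1–C3 is lost. No new stereocentre survives, because C1 and C3 of 8 and C1 of 9 become sp2 in 10, so the face of methylene transfer is irrelevant and C8 and C10 are untouched. The step needs methylene transfer at C1=C3 rather than C4=C5 and internal rather than external bond cleavage: the oxygen substituent makes C1=C3 the most nucleophilic alkene for the electrophilic carbenoid (C4=C5 is tetrasubstituted and not oxygen-activated), and the secondary ring-enlarged radical is favoured over a primary exocyclic one. DMF/pyridine buffers HCl so that acid-induced opening of the vinyl siloxycyclopropane and loss of the C8 silyl ether should be suppressed.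

**Step 7**
Reactants: 10 (4aS,6R)-6-[(tert-butyldimethylsilyl)oxy]-1,4a-dimethyl-5,6,7,8-tetrahydronaphthalen-2(4aH)-one
Product: 11 (4aR,6R)-6-[(tert-butyldimethylsilyl)oxy]-1,4a-dimethyl-4,4a,5,6,7,8-hexahydronaphthalen-2(3H)-one
Conditions: H2 (1 atm), RhCl(PPh3)3 (10 mol%), benzene/EtOH, rt
Reagents that add atoms: none
Why: Homogeneous hydrogenation with RhCl(PPh3)3 reduces the disubstituted C1=C2 bond of a 1,4-dien-3-one and leaves the tetrasubstituted C4=C5 enone, as is standard for steroidal 1,4-dien-3-ones.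

**Step 8**
Reactants: 11 (4aR,6R)-6-[(tert-butyldimethylsilyl)oxy]-1,4a-dimethyl-4,4a,5,6,7,8-hexahydronaphthalen-2(3H)-one
Product: 12 (2S,4aR,6R)-6-[(tert-butyldimethylsilyl)oxy]-1,4a-dimethyl-2,3,4,4a,5,6,7,8-octahydronaphthalen-2-ol
Conditions: NaBH4, CeCl3·7H2O, MeOH, −78 to 0 °C
Reagents that add atoms: none
Why: Luche 1,2-reduction of the enone, with hydride delivered axially to C3 from the α-face anti to the C10 methyl, should give the pseudo-equatorial 3β-alcohol (3S).

**Step 9**
Reactants: 12 (2S,4aR,6R)-6-[(tert-butyldimethylsilyl)oxy]-1,4a-dimethyl-2,3,4,4a,5,6,7,8-octahydronaphthalen-2-ol; 13 (2E)-3-methylpent-2-enoic acid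
Product: 14 (2S,4aR,6R)-6-[(tert-butyldimethylsilyl)oxy]-1,4a-dimethyl-2,3,4,4a,5,6,7,8-octahydronaphthalen-2-yl (2E)-3-methylpent-2-enoate
Conditions: DCC, DMAP (cat.), CH2Cl2, 0 °C to rt
Reagents that add atoms: none
Why: Steglich esterification acylates the allylic alcohol with retention at C3 and, run cold with catalytic DMAP, should not isomerise the E-enoate.

**Step 10**
Reactants: 14 (2S,4aR,6R)-6-[(tert-butyldimethylsilyl)oxy]-1,4a-dimethyl-2,3,4,4a,5,6,7,8-octahydronaphthalen-2-yl (2E)-3-methylpent-2-enoate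
Product: 15 (2S,4aR,6R)-6-hydroxy-1,4a-dimethyl-2,3,4,4a,5,6,7,8-octahydronaphthalen-2-yl (2E)-3-methylpent-2-enoate
Conditions: HF·pyridine, pyridine, THF, 0 °C to rt
Reagents that add atoms: none
Why: Buffered fluoride cleaves the equatorial secondary silyl ether without ionising or hydrolysing the allylic C3 ester.

**Step 11**
Reactants: 15 (2S,4aR,6R)-6-hydroxy-1,4a-dimethyl-2,3,4,4a,5,6,7,8-octahydronaphthalen-2-yl (2E)-3-methylpent-2-enoate
Product: 16 (2S,4aR)-1,4a-dimethyl-6-oxo-2,3,4,4a,5,6,7,8-octahydronaphthalen-2-yl (2E)-3-methylpent-2-enoate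
Conditions: Dess–Martin periodinane, pyridine, CH2Cl2, rt
Reagents that add atoms: none
Why: Dess–Martin oxidation of the secondary alcohol gives the C8 ketone under neutral conditions, so the relay stereocentre is erased only after C10 and C3 are in place.

**Step 12**
Reactants: 16 (2S,4aR)-1,4a-dimethyl-6-oxo-2,3,4,4a,5,6,7,8-octahydronaphthalen-2-yl (2E)-3-methylpent-2-enoate
Product: 18 (2S,4aR,7S)-1,4a-dimethyl-6-oxo-7-(prop-2-en-1-yl)-2,3,4,4a,5,6,7,8-octahydronaphthalen-2-yl (2E)-3-methylpent-2-enoate, via C7-epimeric allyl ketone mixture 17 (not isolated)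
Conditions: LiN(SiMe3)2, THF, −78 °C; allyl bromide, DMPU, −78 to −20 °C; crude, DBU, toluene, rt
Reagents that add atoms: allyl bromide C=CCBr
Why: Kinetic ketone enolate alkylation should occur at C7 rather than at neopentyl C9 (next to quaternary C10) and faster than enoate deprotonation, and DBU then equilibrates C7 through the enol so that the allyl group should end mainly equatorial (7β), the minor epimer being separated and re-equilibrated.

**Step 13**
Reactants: 18 (2S,4aR,7S)-1,4a-dimethyl-6-oxo-7-(prop-2-en-1-yl)-2,3,4,4a,5,6,7,8-octahydronaphthalen-2-yl (2E)-3-methylpent-2-enoate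
Product: 19 (2S,4aR,6R,7S)-6-hydroxy-1,4a-dimethyl-7-(prop-2-en-1-yl)-2,3,4,4a,5,6,7,8-octahydronaphthalen-2-yl (2E)-3-methylpent-2-enoate
Conditions: LiBH(s-Bu)3 (L-Selectride), THF, −78 °C; aq NaOH, H2O2, 0 °C
Reagents that add atoms: none
Why: The bulky trialkylborohydride attacks the C8 carbonyl equatorially from the α-side, away from the syn-axial C14 methyl, to give the axial 8β-alcohol cis to the 7β-allyl group, while the hindered β,β-disubstituted enoate is not reduced at −78 °C.

**Step 14**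
Reactants: 19 (2S,4aR,6R,7S)-6-hydroxy-1,4a-dimethyl-7-(prop-2-en-1-yl)-2,3,4,4a,5,6,7,8-octahydronaphthalen-2-yl (2E)-3-methylpent-2-enoate
Product: 20 (2S,4aR,6R,7S)-6-(acetyloxy)-1,4a-dimethyl-7-(prop-2-en-1-yl)-2,3,4,4a,5,6,7,8-octahydronaphthalen-2-yl (2E)-3-methylpent-2-enoate
Conditions: Ac2O, DMAP, pyridine, 40 °C
Reagents that add atoms: acetic anhydride CC(=O)OC(C)=O
Why: DMAP-catalysed acetylation caps the hindered axial alcohol before any C12 carbonyl exists, so the cis-γ-lactone cannot form later.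

**Step 15**
Reactants: 20 (2S,4aR,6R,7S)-6-(acetyloxy)-1,4a-dimethyl-7-(prop-2-en-1-yl)-2,3,4,4a,5,6,7,8-octahydronaphthalen-2-yl (2E)-3-methylpent-2-enoate
Product: 22 (2S,4aR,6R,7R)-6-(acetyloxy)-1,4a-dimethyl-7-(2-oxoethyl)-2,3,4,4a,5,6,7,8-octahydronaphthalen-2-yl (2E)-3-methylpent-2-enoate, via vicinal diol 21 (not isolated)
Conditions: OsO4 (2 mol%), NaIO4, 2,6-lutidine, dioxane/H2O, rt
Reagents that add atoms: osmium tetroxide O=[Os](=O)(=O)=O (catalytic oxygen carrier); sodium periodate [Na+].[O-]I(=O)(=O)=O (terminal oxidant)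
Why: Lemieux–Johnson cleavage should take the unhindered monosubstituted alkene in preference to the shielded tetrasubstituted C4=C5 bond and the electron-poor enoate, giving the C11–C12 aldehyde.

**Step 16**
Reactants: 22 (2S,4aR,6R,7R)-6-(acetyloxy)-1,4a-dimethyl-7-(2-oxoethyl)-2,3,4,4a,5,6,7,8-octahydronaphthalen-2-yl (2E)-3-methylpent-2-enoate
Product: 24 (2S,4aR,6R,7R)-6-(acetyloxy)-1,4a-dimethyl-7-(3-oxoprop-1-en-2-yl)-2,3,4,4a,5,6,7,8-octahydronaphthalen-2-yl (2E)-3-methylpent-2-enoate, via Mannich base 23 (not isolated)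
Conditions: CH2=NMe2+ I− (Eschenmoser's salt), Et3N, CH2Cl2, rt
Reagents that add atoms: N,N-dimethylmethyleneiminium iodide C=[N+](C)C.[I-]
Why: α-Methylenation of an aldehyde by Mannich reaction at C11 and β-elimination of dimethylamine installs C13 under weakly basic conditions that both esters tolerate, without touching C7.

**Step 17**
Reactants: 24 (2S,4aR,6R,7R)-6-(acetyloxy)-1,4a-dimethyl-7-(3-oxoprop-1-en-2-yl)-2,3,4,4a,5,6,7,8-octahydronaphthalen-2-yl (2E)-3-methylpent-2-enoate
Product: 25 2-[(2R,3R,4aR,7S)-3-(acetyloxy)-4a,8-dimethyl-7-{[(2E)-3-methylpent-2-enoyl]oxy}-1,2,3,4,4a,5,6,7-octahydronaphthalen-2-yl]prop-2-enoic acid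
Conditions: NaClO2, NaH2PO4, 2-methylbut-2-ene (excess), t-BuOH/H2O, 0 °C to rt
Reagents that add atoms: sodium chlorite [Na+].[O-]Cl=O
Why: Pinnick oxidation converts the 2-substituted acrolein into the acrylic acid, the alkene scavenger intercepting hypochlorite before it can reach C4=C5.

**Step 18**
Reactants: 25 2-[(2R,3R,4aR,7S)-3-(acetyloxy)-4a,8-dimethyl-7-{[(2E)-3-methylpent-2-enoyl]oxy}-1,2,3,4,4a,5,6,7-octahydronaphthalen-2-yl]prop-2-enoic acid
Product: 26 methyl 2-[(2R,3R,4aR,7S)-3-(acetyloxy)-4a,8-dimethyl-7-{[(2E)-3-methylpent-2-enoyl]oxy}-1,2,3,4,4a,5,6,7-octahydronaphthalen-2-yl]prop-2-enoate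
Conditions: TMSCHN2, MeOH/toluene, 0 °C
Reagents that add atoms: (trimethylsilyl)diazomethane C[Si](C)(C)C=[N+]=[N-]
Why: Base-free methyl esterification of the carboxylic acid with the diazoalkane avoids conjugate addition to the acrylate and vinylogous loss of the C8 acetate.

**Compound list**

1 | hex-4-yn-1-ol | CC#CCCCO | starting material
2 | hex-4-ynal | CC#CCCC=O | intermediate
3 | tributyl(2-methylprop-2-en-1-yl)stannane | C=C(C)C[Sn](CCCC)(CCCC)CCCC | starting material
4 | (4R)-2-methylnon-1-en-7-yn-4-ol | C=C(C)C[C@H](O)CCC#CC | intermediate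
5 | (4R)-4-[(tert-butyldimethylsilyl)oxy]-2-methylnon-1-en-7-yne | C=C(C)C[C@H](O[Si](C)(C)C(C)(C)C)CCC#CC | intermediate
6 | (6R,7aS)-6-[(tert-butyldimethylsilyl)oxy]-3,7a-dimethyl-1,4,5,6,7,7a-hexahydro-2H-inden-2-one (2-nor enone; 8α-silyloxy trans to 10β-methyl) | C1CC2=C(C)C(=O)C[C@]2(C)C[C@@H]1O[Si](C)(C)C(C)(C)C | intermediate
7 | (6R,7aS)-6-[(tert-butyldimethylsilyl)oxy]-3,7a-dimethyl-2-[(trimethylsilyl)oxy]-5,6,7,7a-tetrahydro-4H-indene | C1CC2=C(C)C(O[Si](C)(C)C)=C[C@]2(C)C[C@@H]1O[Si](C)(C)C(C)(C)C | intermediate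
8 | siloxycyclopropane: 7 with a CH2 (C2) bridging indene C1 and C2 (eudesmane C1 and C3), OSiMe3 on the ring-fusion carbon, C4=C5 intact; cyclopropane face not defined | C1CC2=C(C)C3(O[Si](C)(C)C)CC3[C@]2(C)C[C@@H]1O[Si](C)(C)C(C)(C)C | intermediate
9 | (4aR,6R)-6-[(tert-butyldimethylsilyl)oxy]-4-chloro-1,4a-dimethyl-4,4a,5,6,7,8-hexahydronaphthalen-2(3H)-one (chloride on eudesmane C1; epimers at that carbon) | C1CC2=C(C)C(=O)CC(Cl)[C@]2(C)C[C@@H]1O[Si](C)(C)C(C)(C)C | intermediate
10 | (4aS,6R)-6-[(tert-butyldimethylsilyl)oxy]-1,4a-dimethyl-5,6,7,8-tetrahydronaphthalen-2(4aH)-one | C1CC2=C(C)C(=O)C=C[C@]2(C)C[C@@H]1O[Si](C)(C)C(C)(C)C | intermediate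
11 | (4aR,6R)-6-[(tert-butyldimethylsilyl)oxy]-1,4a-dimethyl-4,4a,5,6,7,8-hexahydronaphthalen-2(3H)-one | C1CC2=C(C)C(=O)CC[C@]2(C)C[C@@H]1O[Si](C)(C)C(C)(C)C | intermediate
12 | (2S,4aR,6R)-6-[(tert-butyldimethylsilyl)oxy]-1,4a-dimethyl-2,3,4,4a,5,6,7,8-octahydronaphthalen-2-ol | C1CC2=C(C)[C@@H](O)CC[C@]2(C)C[C@@H]1O[Si](C)(C)C(C)(C)C | intermediate
13 | (2E)-3-methylpent-2-enoic acid | CC/C(C)=C/C(=O)O | starting material
14 | (2S,4aR,6R)-6-[(tert-butyldimethylsilyl)oxy]-1,4a-dimethyl-2,3,4,4a,5,6,7,8-octahydronaphthalen-2-yl (2E)-3-methylpent-2-enoate | C1CC2=C(C)[C@@H](OC(=O)/C=C(\C)CC)CC[C@]2(C)C[C@@H]1O[Si](C)(C)C(C)(C)C | intermediate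
15 | (2S,4aR,6R)-6-hydroxy-1,4a-dimethyl-2,3,4,4a,5,6,7,8-octahydronaphthalen-2-yl (2E)-3-methylpent-2-enoate | C1CC2=C(C)[C@@H](OC(=O)/C=C(\C)CC)CC[C@]2(C)C[C@@H]1O | intermediate
16 | (2S,4aR)-1,4a-dimethyl-6-oxo-2,3,4,4a,5,6,7,8-octahydronaphthalen-2-yl (2E)-3-methylpent-2-enoate | C1CC2=C(C)[C@@H](OC(=O)/C=C(\C)CC)CC[C@]2(C)CC1=O | intermediate
17 | (2S,4aR)-1,4a-dimethyl-6-oxo-7-(prop-2-en-1-yl)-2,3,4,4a,5,6,7,8-octahydronaphthalen-2-yl (2E)-3-methylpent-2-enoate, mixture of C7 epimers | C=CCC1CC2=C(C)[C@@H](OC(=O)/C=C(\C)CC)CC[C@]2(C)CC1=O | intermediate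
18 | (2S,4aR,7S)-1,4a-dimethyl-6-oxo-7-(prop-2-en-1-yl)-2,3,4,4a,5,6,7,8-octahydronaphthalen-2-yl (2E)-3-methylpent-2-enoate (7β-allyl) | C=CC[C@H]1CC2=C(C)[C@@H](OC(=O)/C=C(\C)CC)CC[C@]2(C)CC1=O | intermediate
19 | (2S,4aR,6R,7S)-6-hydroxy-1,4a-dimethyl-7-(prop-2-en-1-yl)-2,3,4,4a,5,6,7,8-octahydronaphthalen-2-yl (2E)-3-methylpent-2-enoate (8β-OH) | C=CC[C@H]1CC2=C(C)[C@@H](OC(=O)/C=C(\C)CC)CC[C@]2(C)C[C@H]1O | intermediate
20 | (2S,4aR,6R,7S)-6-(acetyloxy)-1,4a-dimethyl-7-(prop-2-en-1-yl)-2,3,4,4a,5,6,7,8-octahydronaphthalen-2-yl (2E)-3-methylpent-2-enoate | C=CC[C@H]1CC2=C(C)[C@@H](OC(=O)/C=C(\C)CC)CC[C@]2(C)C[C@H]1OC(C)=O | intermediate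
21 | (2S,4aR,6R,7R)-6-(acetyloxy)-7-(2,3-dihydroxypropyl)-1,4a-dimethyl-2,3,4,4a,5,6,7,8-octahydronaphthalen-2-yl (2E)-3-methylpent-2-enoate, carbinol epimers | OCC(O)C[C@H]1CC2=C(C)[C@@H](OC(=O)/C=C(\C)CC)CC[C@]2(C)C[C@H]1OC(C)=O | intermediate
22 | (2S,4aR,6R,7R)-6-(acetyloxy)-1,4a-dimethyl-7-(2-oxoethyl)-2,3,4,4a,5,6,7,8-octahydronaphthalen-2-yl (2E)-3-methylpent-2-enoate | O=CC[C@H]1CC2=C(C)[C@@H](OC(=O)/C=C(\C)CC)CC[C@]2(C)C[C@H]1OC(C)=O | intermediate
23 | (2S,4aR,6R,7R)-6-(acetyloxy)-7-[3-(dimethylamino)-1-oxopropan-2-yl]-1,4a-dimethyl-2,3,4,4a,5,6,7,8-octahydronaphthalen-2-yl (2E)-3-methylpent-2-enoate, side-chain epimers | CN(C)CC(C=O)[C@H]1CC2=C(C)[C@@H](OC(=O)/C=C(\C)CC)CC[C@]2(C)C[C@H]1OC(C)=O | intermediate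
24 | (2S,4aR,6R,7R)-6-(acetyloxy)-1,4a-dimethyl-7-(3-oxoprop-1-en-2-yl)-2,3,4,4a,5,6,7,8-octahydronaphthalen-2-yl (2E)-3-methylpent-2-enoate | C=C(C=O)[C@H]1CC2=C(C)[C@@H](OC(=O)/C=C(\C)CC)CC[C@]2(C)C[C@H]1OC(C)=O | intermediate
25 | 2-[(2R,3R,4aR,7S)-3-(acetyloxy)-4a,8-dimethyl-7-{[(2E)-3-methylpent-2-enoyl]oxy}-1,2,3,4,4a,5,6,7-octahydronaphthalen-2-yl]prop-2-enoic acid | C=C(C(=O)O)[C@H]1CC2=C(C)[C@@H](OC(=O)/C=C(\C)CC)CC[C@]2(C)C[C@H]1OC(C)=O | intermediate
26 | methyl 2-[(2R,3R,4aR,7S)-3-(acetyloxy)-4a,8-dimethyl-7-{[(2E)-3-methylpent-2-enoyl]oxy}-1,2,3,4,4a,5,6,7-octahydronaphthalen-2-yl]prop-2-enoate (3S,7R,8R,10R in eudesmane numbering) | C=C(C(=O)OC)[C@H]1CC2=C(C)[C@@H](OC(=O)/C=C(\C)CC)CC[C@]2(C)C[C@H]1OC(C)=O | target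

**Totals**

Total step count: 18. Longest linear sequence: 18 steps (1 to 26).

**Steps most likely to fail**

Step 4. Insertion of a 1,1-disubstituted alkene on a four-atom tether into the cobalt–alkyne complex is slow, so catalyst deactivation and alkyne oligomerisation may outrun cyclocarbonylation, and facial discrimination at C10 may be modest. The fallback sets out from 5 and comes back at 6 by a stepwise group-4 route. Cp2ZrCl2 with two equivalents of n-BuLi (THF, −78 °C to rt) generates Cp2Zr (divalent zirconium), which couples the alkene and the alkyne reversibly to the zirconabicycle F1. Because this coupling is under thermodynamic control, the equatorial silyloxy group should again place C14 trans to it. CO (1 atm, 0 °C) then inserts into the Zr–CH2 bond, and iodine work-up releases enone 6.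

Step 6. The trimethylsilyl dienol ether may hydrolyse before methylene transfer, or the vinyl siloxycyclopropane may open by protonation or Lewis-acid attack without ring enlargement instead of by one-electron β-scission; the C8 silyl ether may also be cleaved by FeCl3. The fallback sets out from 7 and comes back at 10 and keeps the same bond changes. Dibromocarbene (CHBr3, KOt-Bu, pentane, −20 °C) adds to the C1=C3 enol ether bond to give the dibromocyclopropane F2. Warming (toluene, 80 °C) causes electrocyclic opening with loss of bromide and the silyl group, which forms C1–C2 and C2–C3, breaks C1–C3 and gives the 2-bromo dienone F3. Hydrodebromination with zerovalent palladium and formate (Pd(OAc)2, PPh3, HCO2H, Et3N, DMF, 60 °C) then gives 10.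

Step 12. Deprotonation may compete at C9 or at the γ-carbons of the enoate, proton exchange may lead to double allylation, and the C7 epimer ratio after equilibration may be unfavourable. The fallback sets out from 16 and comes back at 18 through 17 by Stork enamine alkylation. Pyrrolidine (cat. TsOH, benzene, azeotropic water removal) gives the less substituted C7=C8 enamine F4, with regiochemistry under thermodynamic control and no strong base near the ester. Allyl bromide (MeCN, reflux) gives the C7-allyl iminium bromide F5. Buffered aqueous hydrolysis (AcOH/NaOAc) returns the epimeric ketone 17, which is equilibrated with DBU to 18 as in step 12.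

**Further compounds**

F1 | step 4 | zirconabicycle: Cp2Zr bridging C4 and C1 of the cyclised enyne (Zr–C4(CH3)=C5, Zr–CH2–C10), 8α-silyloxy, 10β-methyl | CC1=C2CC[C@@H](O[Si](C)(C)C(C)(C)C)C[C@@]2(C)C[Zr]1(C3C=CC=C3)C4C=CC=C4
F2 | step 6 | dibromocyclopropane: 7 with CBr2 bridging eudesmane C1 and C3, OSiMe3 on C3 | C1CC2=C(C)C3(O[Si](C)(C)C)C(Br)(Br)C3[C@]2(C)C[C@@H]1O[Si](C)(C)C(C)(C)C
F3 | step 6 | (4aS,6R)-3-bromo-6-[(tert-butyldimethylsilyl)oxy]-1,4a-dimethyl-5,6,7,8-tetrahydronaphthalen-2(4aH)-one (2-bromo dienone in eudesmane numbering) | C1CC2=C(C)C(=O)C(Br)=C[C@]2(C)C[C@@H]1O[Si](C)(C)C(C)(C)C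
F4 | step 12 | pyrrolidine enamine of 16 (C7=C8, N on C8) | C1=C(N3CCCC3)C[C@@]2(C)CC[C@H](OC(=O)/C=C(\C)CC)C(C)=C2C1
F5 | step 12 | C7-allyl pyrrolidinium (iminium) bromide derived from F4, C7 epimers | C=CCC1C(=[N+]3CCCC3)C[C@@]2(C)CC[C@H](OC(=O)/C=C(\C)CC)C(C)=C2C1.[Br-]
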